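1. The target comes from its C13 PMB ether, made by Julia–Kocienski union (E-C11=C12) of a C11 tetrazolyl sulfone of the bicyclic core with (S)-2-[(4-methoxybenzyl)oxy]-2-methylbut-3-enal (C12–C16; C13 from a palladium-catalysed asymmetric etherification of isoprene monoxide); the 6,17-diacetate comes from Luche reduction and acetylation of a 17-hydroxy-7-en-6-one.
2. That enone comes from the key step: a Lewis acid opens a spiro 3-alkoxycyclobutanone (ring atoms C5, C6, C7, C8) to an enolate/oxocarbenium zwitterion, and the tethered C9=C10 alkene is inserted in a formal [4+2]. The four-membered ring grows by two atoms into ring B, the same C5–C10 bond closes ring A, and loss of the acetal alkoxide from C8 gives C7=C8 and free C17–OH.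
3. Enabling feature: ring B has its oxygen on C6 and, 1,3 to it, C8 carrying the oxygenated C17 and the C7=C8 double bond, so C6(=O)–C7–C8(O) is the retron of a donor–acceptor 3-alkoxycyclobutanone. C10, the methyl-bearing quaternary fusion carbon, is the tertiary (Markovnikov) end of the C9=C10 alkene, and C5, alpha to C6, is the enolate carbon that closes both rings.
4. The cyclobutanone comes from a [2+2] of an aldoketene (from a geraniol-derived acid holding C1–C6, C9–C11, C18–C20) with (R)-2-tert-butyl-4-methylidene-1,3-dioxolane (C7, C8, C17); its acetal carbon is a traceless stereocontrol element, lost as pivalaldehyde.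
5. Ring order: cyclobutanone with a temporary spiro-dioxolane (step 8), then rings B and A together (step 9); no ring is formed afterwards.

Key step: step 9

Remark on numbering: labdane numbering of the target is used throughout (rings A and B = C1–C10, side chain C11–C16 on C9, C17 on C8, C18/C19 on C4, C20 on C10). "Pentanorlabdane" names lack C12–C16. Unless said otherwise the bicyclic intermediates have the target's spatial arrangement (trans ring fusion; C11 on C9 and the C6 oxygen cis to the C10 methyl), as written in the SMILES.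
Assumption 1: the sense of induction in step 9 is derived from a chair model (alkene attack anti to the tert-butyl group, ring oxygen axial); if the opposite sense is found, (S)-3-chloropropane-1,2-diol gives the mirror-image auxiliary and nothing else changes.
Assumption 2: in step 15 the (1R,2R)-ligand is taken to give the (S)-ether; if the sense is the opposite, the (1S,2S)-ligand is used.

Step 1
Reactants: 1 geraniol [(2E)-3,7-dimethylocta-2,6-dien-1-ol]
Product: 2 geranyl TBDPS ether [tert-butyl{[(2E)-3,7-dimethylocta-2,6-dien-1-yl]oxy}diphenylsilane]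
Conditions: TBDPSCl, imidazole, DMF, 0 °C → rt
Reagents that add atoms: tert-butyl(chloro)diphenylsilane, CC(C)(C)[Si](Cl)(c1ccccc1)c1ccccc1
Why: Standard silyl ether formation on a primary allylic alcohol; the bulky silyl group should survive the Grignard, ketene and Lewis acid steps, and the E geometry of the future C9=C10 alkene (C11 cis to C20) is taken from geraniol.

Step 2
Reactants: 2 geranyl TBDPS ether
Product: 4 (4E)-6-[(tert-butyldiphenylsilyl)oxy]-4-methylhex-4-en-1-ol, via ozonide 3 (not isolated)
Conditions: O3 (1 equiv, Sudan Red 7B end point), CH2Cl2, −78 °C; then NaBH4, MeOH, −78 → 0 °C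
Reagents that add atoms: ozone, [O-][O+]=O
Why: Chemoselective ozonolysis of the more electron-rich distal trisubstituted alkene (the proximal one is deactivated by the allylic silyloxy group), with reductive work-up of the ozonide giving the primary alcohol directly.

Step 3
Reactants: 4 (4E)-6-[(tert-butyldiphenylsilyl)oxy]-4-methylhex-4-en-1-ol
Product: 5 {[(2E)-6-bromo-3-methylhex-2-en-1-yl]oxy}(tert-butyl)diphenylsilane
Conditions: CBr4, PPh3, CH2Cl2, 0 °C
Reagents that add atoms: tetrabromomethane, BrC(Br)(Br)Br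
Why: Appel bromination of an unhindered primary alcohol under neutral conditions that leave the allylic silyl ether and the alkene untouched.

Step 4
Reactants: 5 {[(2E)-6-bromo-3-methylhex-2-en-1-yl]oxy}(tert-butyl)diphenylsilane; 6 2,2-dimethyl-5-(propan-2-ylidene)-1,3-dioxane-4,6-dione
Product: 8 5-[(6E)-8-[(tert-butyldiphenylsilyl)oxy]-2,6-dimethyloct-6-en-2-yl]-2,2-dimethyl-1,3-dioxane-4,6-dione, via Grignard reagent 7 (not isolated)
Conditions: Mg, THF, rt → 40 °C; then 6, CuBr·SMe2 (5 mol %), THF, −30 → 0 °C; 1 M HCl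
Reagents that add atoms: none
Why: Grignard formation and copper-catalysed conjugate addition to an alkylidene Meldrum's acid, a doubly activated acceptor that should build the quaternary gem-dimethyl carbon C4 reliably.

Step 5
Reactants: 8 5-[(6E)-8-[(tert-butyldiphenylsilyl)oxy]-2,6-dimethyloct-6-en-2-yl]-2,2-dimethyl-1,3-dioxane-4,6-dione
Product: 9 (7E)-9-[(tert-butyldiphenylsilyl)oxy]-3,3,7-trimethylnon-7-enoic acid
Conditions: DMF/H2O (10:1), 100 °C
Reagents that add atoms: water, O
Why: Hydrolytic opening of the Meldrum's acid ring and decarboxylation of the malonic acid formed, under neutral conditions that the silyl ether should tolerate.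

Step 6
Reactants: 10 (R)-3-chloropropane-1,2-diol; 11 2,2-dimethylpropanal (pivalaldehyde)
Product: 12 (2R,4R)-2-tert-butyl-4-(chloromethyl)-1,3-dioxolane (cis isomer)
Conditions: TsOH·H2O (2 mol %), pentane, reflux, water separator; cis isomer separated by chromatography, trans isomer re-equilibrated under the same conditions
Reagents that add atoms: none
Why: Acid-catalysed acetalisation under thermodynamic control; the stereocentre of the chlorodiol allows the acetal carbon to be obtained in one configuration by isolating the cis diastereomer.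

Step 7
Reactants: 12 (2R,4R)-2-tert-butyl-4-(chloromethyl)-1,3-dioxolane
Product: 13 (2R)-2-tert-butyl-4-methylidene-1,3-dioxolane
Conditions: KOtBu, THF, 0 °C → rt
Reagents that add atoms: none
Why: E2 dehydrochlorination gives the exocyclic enol ether and removes the original stereocentre, so the acetal carbon remains as the only stereocentre (self-regeneration of a stereocentre).

Step 8
Reactants: 9 (7E)-9-[(tert-butyldiphenylsilyl)oxy]-3,3,7-trimethylnon-7-enoic acid; 13 (2R)-2-tert-butyl-4-methylidene-1,3-dioxolane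
Product: 16 spiro-cyclobutanone (6R)-6-tert-butyl-1-[(6E)-8-[(tert-butyldiphenylsilyl)oxy]-2,6-dimethyloct-6-en-2-yl]-5,7-dioxaspiro[3.4]octan-2-one as a mixture of the diastereomers at the two cyclobutane stereocentres (C5 and C8), via acid chloride 14 (not isolated), via ketene 15 (not isolated)
Conditions: (COCl)2, DMF (cat.), CH2Cl2, 0 °C → rt, evaporation; then 13 (3 equiv), Et3N, MeCN, 60 °C, slow addition of 14
Reagents that add atoms: none
Why: Dehydrochlorination of the acid chloride to the aldoketene and thermal ketene–enol ether [2+2] cycloaddition, in which the ketene carbonyl carbon bonds to the nucleophilic CH2 terminus so that the oxygen ends up on C8 (a 3-alkoxycyclobutanone); the two new stereocentres are left uncontrolled because step 9 erases both.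

Step 9
Reactants: 16 spiro-cyclobutanone (diastereomer mixture)
Product: 19 (5R,9S,10S)-11-[(tert-butyldiphenylsilyl)oxy]-17-hydroxy-12,13,14,15,16-pentanorlabd-7-en-6-one, via zwitterion 17 (not isolated), via spiro-acetal cycloadduct 18 (not isolated)
Conditions: EtAlCl2 (1.5 equiv), CH2Cl2, −78 → −40 °C; aq. NaHCO3 work-up; then K2CO3, MeOH, 0 °C, short contact time
Reagents that add atoms: none
Why: Proposed new method: EtAlCl2 binds the strained ketone of 16 and the more substituted C5–C8 bond (donor oxygen on C8, acceptor carbonyl C6) breaks to the aluminium enolate/1,3-dioxolan-4-ylium zwitterion 17, in which both cyclobutane stereocentres are erased, so the whole diastereomer mixture converges. C9 of the E-trisubstituted C9=C10 alkene attacks the cation at C8 (Markovnikov, charge to tertiary C10) and the enolate carbon C5 collapses on C10 on the same alkene face, a formal [4+2] that inserts C9 and C10 into the four-membered ring; the closest known reaction type is the Lewis-acid formal [4+2] cycloaddition of 3-alkoxycyclobutanones with alkenes and allylsilanes, and the proposal goes beyond it in the tethered trisubstituted alkene, the spiro-acetal donor and the auxiliary control. Modes of closure: the leading C8–C9 bond spans a ten-membered array and the transannular C5–C10 bond divides it into ring B (6-enolendo onto the cation) and ring A (6-enolexo) through a chair–chair arrangement that should give the trans fusion. Stereocontrol: C10 (absolute) should follow from attack of the alkene on the dioxolanylium face anti to the tert-butyl group, combined with the chair in which the small ring oxygen rather than C17 is axial and syn to the C10 methyl; C9 follows from suprafacial addition to the E alkene (C11 cis to C20, equatorial); C5 is set by the chair–chair closure and, being alpha to the ketone, is corrected to the trans-fused epimer by the carbonate treatment, which also expels the acetal alkoxide from C8 (E1cB) and releases pivalaldehyde and the C17 hydroxyl. Selectivity needed: C-alkylation with ring closure must outrun proton transfer within 17 and Lewis-acid opening of the acetal, which the low temperature, the proton-scavenging aluminium reagent and the tether (both new bonds form in six-membered arrays) are meant to secure, and the carbonate step is kept short and cold because C9–H is vinylogously acidic.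

Step 10
Reactants: 19 (5R,9S,10S)-11-[(tert-butyldiphenylsilyl)oxy]-17-hydroxy-12,13,14,15,16-pentanorlabd-7-en-6-one
Product: 20 (5R,6S,9S,10S)-11-[(tert-butyldiphenylsilyl)oxy]-12,13,14,15,16-pentanorlabd-7-ene-6,17-diol
Conditions: NaBH4, CeCl3·7H2O, MeOH, −40 °C
Reagents that add atoms: none
Why: Luche 1,2-reduction in which hydride should attack C6 from the face opposite the axial C10 and C4 methyl groups, placing the new hydroxyl axial and cis to the C10 methyl as in the target.

Step 11
Reactants: 20 (5R,6S,9S,10S)-11-[(tert-butyldiphenylsilyl)oxy]-12,13,14,15,16-pentanorlabd-7-ene-6,17-diol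
Product: 21 (5R,6S,9S,10S)-11-[(tert-butyldiphenylsilyl)oxy]-12,13,14,15,16-pentanorlabd-7-ene-6,17-diyl diacetate
Conditions: Ac2O, pyridine, DMAP (cat.), CH2Cl2, rt
Reagents that add atoms: acetic anhydride, CC(=O)OC(C)=O
Why: Nucleophile-catalysed acylation that esterifies both the primary allylic C17 hydroxyl and the hindered axial C6 hydroxyl without touching a stereocentre.

Step 12
Reactants: 21 (5R,6S,9S,10S)-11-[(tert-butyldiphenylsilyl)oxy]-12,13,14,15,16-pentanorlabd-7-ene-6,17-diyl diacetate
Product: 22 (5R,6S,9S,10S)-11-hydroxy-12,13,14,15,16-pentanorlabd-7-ene-6,17-diyl diacetate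
Conditions: HF·pyridine, pyridine, THF, 0 °C → rt
Reagents that add atoms: none
Why: Fluoride-mediated desilylation under buffered, weakly acidic conditions that should neither cleave nor migrate the acetates.

Step 13
Reactants: 22 (5R,6S,9S,10S)-11-hydroxy-12,13,14,15,16-pentanorlabd-7-ene-6,17-diyl diacetate
Product: 23 11-[(1-phenyl-1H-tetrazol-5-yl)sulfanyl]-12,13,14,15,16-pentanorlabd-7-ene-6,17-diyl diacetate (target arrangement at C5, C6, C9, C10)
Conditions: 1-phenyl-1H-tetrazole-5-thiol, PPh3, DIAD, THF, 0 °C → rt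
Reagents that add atoms: 1-phenyl-1H-tetrazole-5-thiol, Sc1nnnn1-c1ccccc1
Why: Mitsunobu thioetherification of the primary alcohol with the acidic tetrazole thiol (SN2 at C11, no stereocentre involved).

Step 14
Reactants: 23 11-[(1-phenyl-1H-tetrazol-5-yl)sulfanyl]-12,13,14,15,16-pentanorlabd-7-ene-6,17-diyl diacetate
Product: 24 11-[(1-phenyl-1H-tetrazol-5-yl)sulfonyl]-12,13,14,15,16-pentanorlabd-7-ene-6,17-diyl diacetate (target arrangement at C5, C6, C9, C10)
Conditions: (NH4)6Mo7O24·4H2O (10 mol %), H2O2 (30 % aq.), EtOH, 0 °C → rt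
Reagents that add atoms: hydrogen peroxide, OO
Why: Molybdate-catalysed peroxide oxidation of sulfide to sulfone, expected to be chemoselective over the C7=C8 alkene, which is deactivated by two allylic acetates.

Step 15
Reactants: 25 2-methyl-2-vinyloxirane (racemic isoprene monoxide); 26 (4-methoxyphenyl)methanol
Product: 27 (2S)-2-[(4-methoxybenzyl)oxy]-2-methylbut-3-en-1-ol
Conditions: Pd2(dba)3·CHCl3 (1 mol %), (1R,2R)-N,N'-bis[2-(diphenylphosphanyl)benzoyl]cyclohexane-1,2-diamine (3 mol %), Et3B (1 mol %), CH2Cl2, rt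
Reagents that add atoms: none
Why: Palladium-catalysed dynamic kinetic asymmetric allylic etherification: the diastereomeric allylpalladium intermediates from the racemic epoxide interconvert, and boron-assisted delivery of the alcohol to the tertiary terminus sets the C13 stereocentre under ligand control.

Step 16
Reactants: 27 (2S)-2-[(4-methoxybenzyl)oxy]-2-methylbut-3-en-1-ol
Product: 28 (2S)-2-[(4-methoxybenzyl)oxy]-2-methylbut-3-enal
Conditions: Dess–Martin periodinane, NaHCO3, CH2Cl2, 0 °C → rt
Reagents that add atoms: none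
Why: Dess–Martin oxidation of the primary alcohol to an aldehyde that has no alpha hydrogen and so cannot epimerise at C13.

Step 17
Reactants: 24 11-[(1-phenyl-1H-tetrazol-5-yl)sulfonyl]-12,13,14,15,16-pentanorlabd-7-ene-6,17-diyl diacetate; 28 (2S)-2-[(4-methoxybenzyl)oxy]-2-methylbut-3-enal
Product: 29 (5R,6S,9S,10S,11E,13S)-13-[(4-methoxybenzyl)oxy]labda-7,11,14-triene-6,17-diyl diacetate
Conditions: KN(SiMe3)2, DME, −60 °C → rt (base added to the mixture of 24 and 28)
Reagents that add atoms: none
Why: Julia–Kocienski olefination: the sulfonyl carbanion adds to the non-enolisable aldehyde, and Smiles rearrangement with loss of SO2 and the tetrazolone should give the E alkene C11=C12 (potassium counter-ion, DME, alpha-branched aldehyde), with C13 carried unchanged from 28.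

Step 18
Reactants: 29 (5R,6S,9S,10S,11E,13S)-13-[(4-methoxybenzyl)oxy]labda-7,11,14-triene-6,17-diyl diacetate
Product: 30 (5R,6S,9S,10S,11E,13S)-13-hydroxylabda-7,11,14-triene-6,17-diyl diacetate (CNP0103498.1)
Conditions: DDQ, CH2Cl2/pH 7 phosphate buffer (10:1), 0 °C
Reagents that add atoms: none
Why: Oxidative cleavage of the 4-methoxybenzyl ether with DDQ under buffered conditions should free the tertiary C13 alcohol without touching the acetates or the alkenes.

Compound list
1 | geraniol, (2E)-3,7-dimethylocta-2,6-dien-1-ol | CC(C)=CCC/C(C)=C/CO | starting material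
2 | tert-butyl{[(2E)-3,7-dimethylocta-2,6-dien-1-yl]oxy}diphenylsilane | CC(C)=CCC/C(C)=C/CO[Si](c1ccccc1)(c1ccccc1)C(C)(C)C | intermediate
3 | ozonide, 5-[(3E)-5-[(tert-butyldiphenylsilyl)oxy]-3-methylpent-3-en-1-yl]-3,3-dimethyl-1,2,4-trioxolane (not isolated) | CC1(C)OOC(CC/C(C)=C/CO[Si](c2ccccc2)(c2ccccc2)C(C)(C)C)O1 | intermediate
4 | (4E)-6-[(tert-butyldiphenylsilyl)oxy]-4-methylhex-4-en-1-ol | OCCC/C(C)=C/CO[Si](c1ccccc1)(c1ccccc1)C(C)(C)C | intermediate
5 | {[(2E)-6-bromo-3-methylhex-2-en-1-yl]oxy}(tert-butyl)diphenylsilane | BrCCC/C(C)=C/CO[Si](c1ccccc1)(c1ccccc1)C(C)(C)C | intermediate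
6 | 2,2-dimethyl-5-(propan-2-ylidene)-1,3-dioxane-4,6-dione | CC(C)=C1C(=O)OC(C)(C)OC1=O | starting material
7 | Grignard reagent, bromo[(4E)-6-[(tert-butyldiphenylsilyl)oxy]-4-methylhex-4-en-1-yl]magnesium (not isolated) | Br[Mg]CCC/C(C)=C/CO[Si](c1ccccc1)(c1ccccc1)C(C)(C)C | intermediate
8 | 5-[(6E)-8-[(tert-butyldiphenylsilyl)oxy]-2,6-dimethyloct-6-en-2-yl]-2,2-dimethyl-1,3-dioxane-4,6-dione | CC1(C)OC(=O)C(C(C)(C)CCC/C(C)=C/CO[Si](c2ccccc2)(c2ccccc2)C(C)(C)C)C(=O)O1 | intermediate
9 | (7E)-9-[(tert-butyldiphenylsilyl)oxy]-3,3,7-trimethylnon-7-enoic acid | OC(=O)CC(C)(C)CCC/C(C)=C/CO[Si](c1ccccc1)(c1ccccc1)C(C)(C)C | intermediate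
10 | (R)-3-chloropropane-1,2-diol | ClC[C@H](O)CO | starting material
11 | 2,2-dimethylpropanal | CC(C)(C)C=O | starting material
12 | (2R,4R)-2-tert-butyl-4-(chloromethyl)-1,3-dioxolane | CC(C)(C)[C@@H]1OC[C@H](CCl)O1 | intermediate
13 | (2R)-2-tert-butyl-4-methylidene-1,3-dioxolane | CC(C)(C)[C@@H]1OCC(=C)O1 | intermediate
14 | (7E)-9-[(tert-butyldiphenylsilyl)oxy]-3,3,7-trimethylnon-7-enoyl chloride (not isolated) | ClC(=O)CC(C)(C)CCC/C(C)=C/CO[Si](c1ccccc1)(c1ccccc1)C(C)(C)C | intermediate
15 | ketene, (7E)-9-[(tert-butyldiphenylsilyl)oxy]-3,3,7-trimethylnona-1,7-dien-1-one (not isolated) | O=C=CC(C)(C)CCC/C(C)=C/CO[Si](c1ccccc1)(c1ccccc1)C(C)(C)C | intermediate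
16 | (6R)-6-tert-butyl-1-[(6E)-8-[(tert-butyldiphenylsilyl)oxy]-2,6-dimethyloct-6-en-2-yl]-5,7-dioxaspiro[3.4]octan-2-one, diastereomer mixture at the two cyclobutane stereocentres | O=C1CC2(CO[C@@H](C(C)(C)C)O2)C1C(C)(C)CCC/C(C)=C/CO[Si](c3ccccc3)(c4ccccc4)C(C)(C)C | intermediate
17 | enolate/1,3-dioxolan-4-ylium zwitterion from C5–C8 cleavage of 16, aluminium-bound at the enolate oxygen (not isolated) | [O-]C(CC1=[O+][C@H](C(C)(C)C)OC1)=CC(C)(C)CCC/C(C)=C/CO[Si](c2ccccc2)(c3ccccc3)C(C)(C)C | intermediate
18 | spiro-acetal cycloadduct, trans-decal-6-one with the (R)-2-tert-butyl-1,3-dioxolane spiro at C8, ring oxygen axial (not isolated) | CC(C)(C)[Si](c4ccccc4)(c5ccccc5)OC[C@@H]1[C@@]3(CO[C@@H](C(C)(C)C)O3)CC(=O)[C@@H]2C(C)(C)CCC[C@@]12C | intermediate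
19 | (5R,9S,10S)-11-[(tert-butyldiphenylsilyl)oxy]-17-hydroxy-12,13,14,15,16-pentanorlabd-7-en-6-one | CC(C)(C)[Si](c3ccccc3)(c4ccccc4)OC[C@@H]1C(CO)=CC(=O)[C@@H]2C(C)(C)CCC[C@@]12C | intermediate
20 | (5R,6S,9S,10S)-11-[(tert-butyldiphenylsilyl)oxy]-12,13,14,15,16-pentanorlabd-7-ene-6,17-diol | CC(C)(C)[Si](c3ccccc3)(c4ccccc4)OC[C@@H]1C(CO)=C[C@H](O)[C@@H]2C(C)(C)CCC[C@@]12C | intermediate
21 | (5R,6S,9S,10S)-11-[(tert-butyldiphenylsilyl)oxy]-12,13,14,15,16-pentanorlabd-7-ene-6,17-diyl diacetate | CC(C)(C)[Si](c3ccccc3)(c4ccccc4)OC[C@@H]1C(COC(C)=O)=C[C@H](OC(C)=O)[C@@H]2C(C)(C)CCC[C@@]12C | intermediate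
22 | (5R,6S,9S,10S)-11-hydroxy-12,13,14,15,16-pentanorlabd-7-ene-6,17-diyl diacetate | OC[C@@H]1C(COC(C)=O)=C[C@H](OC(C)=O)[C@@H]2C(C)(C)CCC[C@@]12C | intermediate
23 | 11-[(1-phenyl-1H-tetrazol-5-yl)sulfanyl]-12,13,14,15,16-pentanorlabd-7-ene-6,17-diyl diacetate, target arrangement | c3ccccc3-n4nnnc4SC[C@@H]1C(COC(C)=O)=C[C@H](OC(C)=O)[C@@H]2C(C)(C)CCC[C@@]12C | intermediate
24 | 11-[(1-phenyl-1H-tetrazol-5-yl)sulfonyl]-12,13,14,15,16-pentanorlabd-7-ene-6,17-diyl diacetate, target arrangement | O=S(=O)(C[C@@H]1C(COC(C)=O)=C[C@H](OC(C)=O)[C@@H]2C(C)(C)CCC[C@@]12C)c3nnnn3-c4ccccc4 | intermediate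
25 | 2-methyl-2-vinyloxirane (racemic) | CC1(CO1)C=C | starting material
26 | (4-methoxyphenyl)methanol | COc1ccc(CO)cc1 | starting material
27 | (2S)-2-[(4-methoxybenzyl)oxy]-2-methylbut-3-en-1-ol | C=C[C@](C)(OCc1ccc(OC)cc1)CO | intermediate
28 | (2S)-2-[(4-methoxybenzyl)oxy]-2-methylbut-3-enal | C=C[C@](C)(OCc1ccc(OC)cc1)C=O | intermediate
29 | (5R,6S,9S,10S,11E,13S)-13-[(4-methoxybenzyl)oxy]labda-7,11,14-triene-6,17-diyl diacetate | C=C[C@](C)(OCc3ccc(OC)cc3)/C=C/[C@@H]1C(COC(C)=O)=C[C@H](OC(C)=O)[C@@H]2C(C)(C)CCC[C@@]12C | intermediate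
30 | (5R,6S,9S,10S,11E,13S)-13-hydroxylabda-7,11,14-triene-6,17-diyl diacetate, CNP0103498.1 | C=C[C@](C)(O)/C=C/[C@@H]1C(COC(C)=O)=C[C@H](OC(C)=O)[C@@H]2C(C)(C)CCC[C@@]12C | target

Total step count: 18. Longest linear sequence: 14 steps (1–5, 8–14, 17, 18).

Steps most likely to fail

Step 9 (key step, proposed new method). The acetal centre may be scrambled by reversible Lewis-acid opening of the dioxolane, or the chair with the ring oxygen axial may not be preferred strongly enough; either would erode the discrimination of the two alkene faces. The zwitterion may also partly collapse by proton transfer to an open-chain beta-alkoxy enone. The fallback sets out from acid 9 and gives up auxiliary control. The ketene from 9 is combined as in step 8 with achiral, commercially available 2,2-dimethyl-4-methylidene-1,3-dioxolane to give the spiro-acetonide cyclobutanone F1. F1 is taken through the Lewis-acid formal [4+2] cycloaddition of 3-alkoxycyclobutanones with alkenes in its auxiliary-free form (EtAlCl2, then K2CO3/MeOH, acetone being lost), which should give 19 together with its enantiomer F2 as the racemate. The racemate is resolved by preparative chromatography on a chiral stationary phase, and 19 re-enters the route at step 10.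

Step 8. Dimerisation or oligomerisation of the hindered aldoketene may outrun its cycloaddition to the acid-sensitive enol ether. The fallback sets out from acid 9 and comes back at 16. The dianion of 9 (LiN(iPr)2, THF, −78 °C) is chlorinated with CCl4 to the chloro acid F3. Its acid chloride F4 (oxalyl chloride) is dehydrochlorinated with Et3N in the presence of 13 to the more electrophilic chloroketene F5, whose [2+2] adduct is the chlorocyclobutanone F6. Reductive dechlorination of F6 with Zn(Cu), NH4Cl, MeOH should give 16.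

Step 17. The sulfonyl carbanion may be consumed by acyl transfer from the neighbouring C17 acetate or by ester enolisation instead of adding to the hindered aldehyde. The fallback sets out from alcohol 22, uses non-basic steps and comes back at target 30, so steps 13–16 and 18 are not needed. Dess–Martin oxidation of 22 gives aldehyde F7, and Takai olefination (CrCl2, CHI3, THF) gives the E vinyl iodide F8. Stille coupling of F8 with (E)-3-(tributylstannyl)but-2-en-1-ol (Pd(PPh3)4, CuI, DMF) gives the E,E-dienol F9. Sharpless asymmetric epoxidation of F9 (Ti(OiPr)4, D-(−)-diethyl tartrate, t-BuOOH, molecular sieves, −20 °C) gives the (13R,14R)-epoxy alcohol F10, which is converted (I2, PPh3, imidazole) into the epoxy iodide F11. Reductive opening of F11 with Zn in EtOH transposes the oxygen to C13 and forms the C14=C15 vinyl group, giving 30.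

Further compounds
F1 | step 9 | 6,6-dimethyl-1-[(6E)-8-[(tert-butyldiphenylsilyl)oxy]-2,6-dimethyloct-6-en-2-yl]-5,7-dioxaspiro[3.4]octan-2-one (stereoisomer mixture) | O=C1CC2(COC(C)(C)O2)C1C(C)(C)CCC/C(C)=C/CO[Si](c3ccccc3)(c4ccccc4)C(C)(C)C
F2 | step 9 | enantiomer of 19, (5S,9R,10R)-11-[(tert-butyldiphenylsilyl)oxy]-17-hydroxy-12,13,14,15,16-pentanorlabd-7-en-6-one | CC(C)(C)[Si](c3ccccc3)(c4ccccc4)OC[C@H]1C(CO)=CC(=O)[C@H]2C(C)(C)CCC[C@]12C
F3 | step 8 | (7E)-9-[(tert-butyldiphenylsilyl)oxy]-2-chloro-3,3,7-trimethylnon-7-enoic acid (racemic) | OC(=O)C(Cl)C(C)(C)CCC/C(C)=C/CO[Si](c1ccccc1)(c1ccccc1)C(C)(C)C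
F4 | step 8 | (7E)-9-[(tert-butyldiphenylsilyl)oxy]-2-chloro-3,3,7-trimethylnon-7-enoyl chloride | ClC(=O)C(Cl)C(C)(C)CCC/C(C)=C/CO[Si](c1ccccc1)(c1ccccc1)C(C)(C)C
F5 | step 8 | chloroketene, (7E)-9-[(tert-butyldiphenylsilyl)oxy]-2-chloro-3,3,7-trimethylnona-1,7-dien-1-one | O=C=C(Cl)C(C)(C)CCC/C(C)=C/CO[Si](c1ccccc1)(c1ccccc1)C(C)(C)C
F6 | step 8 | (6R)-6-tert-butyl-1-chloro-1-[(6E)-8-[(tert-butyldiphenylsilyl)oxy]-2,6-dimethyloct-6-en-2-yl]-5,7-dioxaspiro[3.4]octan-2-one (diastereomer mixture) | O=C1CC2(CO[C@@H](C(C)(C)C)O2)C1(Cl)C(C)(C)CCC/C(C)=C/CO[Si](c3ccccc3)(c4ccccc4)C(C)(C)C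
F7 | step 17 | 11-oxo-12,13,14,15,16-pentanorlabd-7-ene-6,17-diyl diacetate, target arrangement | O=C[C@@H]1C(COC(C)=O)=C[C@H](OC(C)=O)[C@@H]2C(C)(C)CCC[C@@]12C
F8 | step 17 | (11E)-12-iodo-13,14,15,16-tetranorlabda-7,11-diene-6,17-diyl diacetate, target arrangement | I/C=C/[C@@H]1C(COC(C)=O)=C[C@H](OC(C)=O)[C@@H]2C(C)(C)CCC[C@@]12C
F9 | step 17 | (11E,13E)-15-hydroxylabda-7,11,13-triene-6,17-diyl diacetate, target arrangement | OC/C=C(C)/C=C/[C@@H]1C(COC(C)=O)=C[C@H](OC(C)=O)[C@@H]2C(C)(C)CCC[C@@]12C
F10 | step 17 | (11E,13R,14R)-13,14-epoxy-15-hydroxylabda-7,11-diene-6,17-diyl diacetate, target arrangement | OC[C@H]1O[C@]1(C)/C=C/[C@@H]2C(COC(C)=O)=C[C@H](OC(C)=O)[C@@H]3C(C)(C)CCC[C@@]23C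
F11 | step 17 | (11E)-13,14-epoxy-15-iodolabda-7,11-diene-6,17-diyl diacetate, epoxide as in F10, target arrangement | IC[C@H]1O[C@]1(C)/C=C/[C@@H]2C(COC(C)=O)=C[C@H](OC(C)=O)[C@@H]3C(C)(C)CCC[C@@]23C
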